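## The problem

The target is a single six-membered carbocycle in which every ring carbon is functionalised. Numbering used throughout: C1 is the tertiary carbinol carrying the C7H2 benzoate, C2 bears the acetate, C3 the benzoate, C4=C5 is the alkene and C6 the ketone. No second ring has to be built, so the task is to close one cyclohexenone around three contiguous stereocentres, C1 (S), C2 (S) and C3 (R), with the C1 hydroxyl cis to O2 and O2 trans to O3. The trans C2/C3 diol is a threo diol and maps onto (2S,3S)-tartaric acid, so these two centres can be bought. C2 must then direct the configuration of the quaternary C1, which no later step can correct. Four oxygens end up differently acylated (benzoate at O3 and O7, acetate at O2, O1 free), while O2 and O3 are equivalent in tartrate and have to be told apart late, by position. The finished molecule is fragile: a γ-acyloxy enone next to a tertiary α-ketol tolerates neither strong base (acyl migration, β-elimination, α-ketol rearrangement) nor hard nucleophiles. The enabling feature is the C1(OH)–C6(=O) tertiary α-ketol: it is the adduct of an acyl anion at C6 with a ketone at C1, so the ring can be closed by umpolung of a C6 aldehyde, and C4=C5 then follows from a β-oxygen at C4.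

## Retrosynthesis

**Ester placement (16 ⇒ 15 ⇒ 14 ⇒ 13 ⇒ 12).** The first bonds cut are the O2–acetyl and O3–benzoyl bonds.
- Target 16 comes from zeylenone 15 by acetylating the secondary C2 hydroxyl beside an unreactive tertiary one.
- 15 comes from acetonide 14 by hydrolysis, and 14 from alcohol 13 by benzoylation.
- 13 comes from the isomeric acetonide 12 by moving the isopropylidene group from the trans O2/O3 pair to the cis O1/O2 pair.
- The neighbouring option, hydrolysing 12 to a triol and benzoylating O3 by reactivity alone, is one step shorter but rests on kinetic discrimination between two secondary alcohols.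
- In the relay each acyl group goes to the only free hydroxyl. Enone 12 carries no open ester problem except O3, since the O7 benzoate is already in place.
- The forward steps must drive the acetal to the cis-fused isomer and acylate without acyl migration.

**Alkene (12 ⇒ 11).** The C4=C5 bond is disconnected by adding a silanol across it, giving β-silyloxy ketone 11.
- Dehydrogenating a C4-unsubstituted ketone would need oxidant, selenium or palladium chemistry next to a free α-ketol.
- Carrying the alkene through the ring closure would give an enal, which diverts a carbene into homoenolate chemistry.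
- The C4 oxygen of 11 comes at no cost from an aldehyde allylation, and its configuration is irrelevant.
- The forward elimination can run in only one direction because C1 is quaternary.

**Ring (11 ⇒ 10).** Cutting C1–C6 opens the ring to keto-aldehyde 10.
- Cuts at C4–C5 or C5–C6 (metathesis, olefination) would leave the quaternary carbinol to a separate addition step.
- Only the C1–C6 cut creates the quaternary centre, the C6 ketone oxidation level and the ring in one event, with the adjacent C2 centre as control element.
- 10 is acyclic; two of its stereocentres are tartrate-derived and the third is disposable.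
- The forward reaction must generate an acyl-anion equivalent at C6 only, close 6-exo onto the ketone, select one ketone face, and work near neutrality.

**Side chains (10 ⇒ 8 ⇒ 7 ⇒ 5 + 6).** The aldehyde of 10 is traced to the terminal alkene of 8 (ozonolysis through ozonide 9), so the sensitive β-silyloxy aldehyde exists for one step only.
- The C1–C7 bond and the O7 benzoate are cut together: 8 from chloromethyl ketone 7 by benzoate displacement, and 7 from methyl ester 5 and chloroiodomethane 6 by carbenoid homologation.
- The alternative, an alkoxymethyllithium adding to an N-methoxy-N-methyl amide, would bring a protected O7 that costs three extra steps (amide formation, deprotection, benzoylation).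
- The forward steps must add the carbenoid once and substitute without epimerising C2.

**Chain and chiral pool (5 ⇒ 4 ⇒ 2 + 3; 2 ⇒ 1).** Silyl ether 5 comes from alcohol 4. Cutting C4–C5 gives aldehyde 2 and allyl bromide 3.
- The allyl group supplies C5, C6 and one sacrificial carbon.
- 2 arises from the C2-symmetric diester 1 by reducing one of two homotopic esters.
- 1 is the commercial acetonide of dimethyl (2S,3S)-tartrate and already holds C2 and C3 of the target in the correct absolute and relative configuration.
- The forward steps must stop at the mono-aldehyde and allylate it in the presence of the remaining ester.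

## Roads not taken

**Alternative 1:** This road cuts the C3–C4 bond of A1, the 1-O-triethylsilyl ether of the target, and leads back to the acyclic ynone A2, whose C3 carboxyl is activated as an N-acyloxyphthalimide.
- Forward key step: cathodic reduction of A2 triggers decarboxylation to an α-benzoyloxy radical at C3. It adds 6-endo to the alkyne terminus C4, the β-carbon of the ynone, and closes the cyclohexenone A1.
- Merits: all four oxygen substituents are final before the ring closes, the conditions are near neutral, the polarity of radical and acceptor is matched, and the end-game is one desilylation.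
- Weak points:
  - C3 is created in the radical step, controlled only by the neighbouring C2 acetate in a flexible chain.
  - A β-acyloxy radical can shift its acyloxy group or fragment.
  - The quaternary C1 and its cis relation to C2 are not touched by the key step and need separate asymmetric chemistry in A2.
  - An electroreductive decarboxylative ynone cyclisation on this substrate class would have to be developed.
- Comparison: after ring closure Alternative 1 is clearly shorter than the chosen plan, which needs five further steps. The chosen plan sets against this that its ring closure forms C1 under control of a purchased neighbour, by a known reaction class.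

**Alternative 2:** This road cuts C1–C6 and C4–C5 together: furfuryl benzoate A3 and 2-bromoacrolein A4 would combine in a Diels–Alder reaction under a chiral boron Lewis acid to give the oxanorbornene A5.
- Forward logic: the furan oxygen bridges C1 and C4. Once C6 is a carbonyl, β-elimination would open the bridge, giving the C1 hydroxyl and C4=C5 together.
- Merits: two C–C bonds, the ring and the quaternary C1 with its C7 benzoate arise in one catalytic enantioselective step from two achiral components. In step economy for the carbon skeleton this road is better than the chosen plan, which needs seven steps to reach 11.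
- Weak points:
  - 2-Substituted furans are reluctant and reversible dienes, so regio- and enantiocontrol with A4 are not assured.
  - The bromo-aldehyde carbon must be degraded by one carbon to the C6 ketone.
  - The C2=C3 alkene of A5 needs anti dioxygenation with two different esters, whereas reagents approaching the exposed exo face give cis products. This forces an epoxide and a regioselective endo opening at C3 next to a quaternary centre.
- Comparison: the chosen plan sets against the shorter skeleton synthesis that the trans C2/C3 relation and the absolute configuration are purchased, and that the C6 carbonyl appears at the right oxidation level in the key step itself.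

**Alternative 3:** This road forms no C–C bond in its key step. The achiral dienol A6, 1-(benzoyloxymethyl)cyclohexa-2,5-dien-1-ol from a Birch reduction sequence, would be epoxidised at one of its two enantiotopic alkenes by a titanium–tartrate–hydroperoxide system to give the syn-epoxy alcohol A7.
- Forward logic: hydroxyl-directed delivery sets C1 and the cis C2 oxygen together. Opening the oxirane at C3 by a benzoate nucleophile with inversion would give the trans 2,3 relation.
- Merits: it is the shortest and cheapest route to the ring. It also differentiates O2 (free) from O3 (benzoate) automatically, which is better than the chosen plan, where an acetonide relay is needed.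
- Weak points:
  - Cyclic cis-alkenes and tertiary allylic alcohols are the least responsive substrates for titanium–tartrate epoxidation, so the enantiotopic group selection, the only source of absolute configuration, is in doubt.
  - The remaining C5=C6 alkene must be turned into the C6 ketone with C4=C5 by an oxidative allylic transposition, carried out beside an oxirane and a tertiary alcohol.
- Comparison: the chosen plan sets against the shorter route an absolute configuration taken from the chiral pool and a ring closure that delivers the C6 ketone directly.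

Key step: step 7

Remarks before the steps:
- Compound 1 is taken as commercially available; it is the acetonide of dimethyl D-tartrate, i.e. of (2S,3S)-tartaric acid.
- C4 is drawn as the 3,4-anti epimer expected to predominate in step 2. The minor C4 epimer is expected to behave alike and to converge at 12, where C4 becomes sp2.
- Names of 11–16 use the target numbering (C1 carbinol, C6 ketone, C7 exocyclic CH2).

## Route

Step 1
Reactants: 1 dimethyl (4S,5S)-2,2-dimethyl-1,3-dioxolane-4,5-dicarboxylate
Product: 2 methyl (4S,5S)-5-formyl-2,2-dimethyl-1,3-dioxolane-4-carboxylate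
Conditions: i-Bu2AlH (1.05 equiv), toluene, −78 °C; MeOH, then aq. KNaC4H4O6; crude aldehyde used at once
Reagents that add atoms: none
Why: Partial ester reduction: at −78 °C one equivalent of i-Bu2AlH stops at the aluminium hemiacetal, which is stabilised by the α-oxygen and releases the aldehyde only on work-up; the two esters of 1 are homotopic, so no regiochemistry arises, and the dioxolane stereocentres are untouched.

Step 2
Reactants: 2 methyl (4S,5S)-5-formyl-2,2-dimethyl-1,3-dioxolane-4-carboxylate; 3 allyl bromide
Product: 4 methyl (4S,5R)-5-[(1R)-1-hydroxybut-3-en-1-yl]-2,2-dimethyl-1,3-dioxolane-4-carboxylate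
Conditions: Zn dust, THF/sat. aq. NH4Cl, 0 °C to rt
Reagents that add atoms: none
Why: Zinc Barbier allylation is selective for the aldehyde over the methyl ester; Felkin–Anh addition anti to the dioxolane C3–O bond should favour the 3,4-anti (4R) alcohol, the trans-acetonide prevents lactonisation onto the ester, and the C4 configuration is erased in step 8.

Step 3
Reactants: 4 methyl (4S,5R)-5-[(1R)-1-hydroxybut-3-en-1-yl]-2,2-dimethyl-1,3-dioxolane-4-carboxylate
Product: 5 methyl (4S,5S)-5-[(1R)-1-[(tert-butyldimethylsilyl)oxy]but-3-en-1-yl]-2,2-dimethyl-1,3-dioxolane-4-carboxylate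
Conditions: t-BuMe2SiOTf, 2,6-lutidine, CH2Cl2, −78 to 0 °C
Reagents that add atoms: tert-butyldimethylsilyl trifluoromethanesulfonate, CC(C)(C)[Si](C)(C)OS(=O)(=O)C(F)(F)F
Why: Silylation of a secondary alcohol with a silyl triflate and a hindered base; the silyl ether masks O4 through the organolithium, ozonolysis and carbene steps and later serves as the leaving group.

Step 4
Reactants: 5 methyl (4S,5S)-5-[(1R)-1-[(tert-butyldimethylsilyl)oxy]but-3-en-1-yl]-2,2-dimethyl-1,3-dioxolane-4-carboxylate; 6 chloroiodomethane
Product: 7 2-chloro-1-[(4S,5S)-5-[(1R)-1-[(tert-butyldimethylsilyl)oxy]but-3-en-1-yl]-2,2-dimethyl-1,3-dioxolan-4-yl]ethan-1-one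
Conditions: ICH2Cl (1.5 equiv), MeLi·LiBr (1.5 equiv), THF, −78 °C; aq. NH4Cl at −78 °C
Reagents that add atoms: none
Why: Ester homologation with chloromethyllithium generated in situ by iodine–lithium exchange: the lithium hemiketal is stable at −78 °C, so the carbenoid adds once and the C1–C7 bond forms without enolising C2.

Step 5
Reactants: 7 2-chloro-1-[(4S,5S)-5-[(1R)-1-[(tert-butyldimethylsilyl)oxy]but-3-en-1-yl]-2,2-dimethyl-1,3-dioxolan-4-yl]ethan-1-one
Product: 8 2-[(4S,5S)-5-[(1R)-1-[(tert-butyldimethylsilyl)oxy]but-3-en-1-yl]-2,2-dimethyl-1,3-dioxolan-4-yl]-2-oxoethyl benzoate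
Conditions: PhCO2K (1.5 equiv), NaI (10 mol %), DMF, rt
Reagents that add atoms: potassium benzoate, [K+].[O-]C(=O)c1ccccc1
Why: SN2 displacement of the activated α-chloro ketone by benzoate with iodide assistance (Finkelstein-type) installs the final C7 benzoate; the weakly basic carboxylate should neither epimerise C2 nor open the dioxolane.

Step 6
Reactants: 8 2-[(4S,5S)-5-[(1R)-1-[(tert-butyldimethylsilyl)oxy]but-3-en-1-yl]-2,2-dimethyl-1,3-dioxolan-4-yl]-2-oxoethyl benzoate
Product: 10 2-[(4S,5S)-5-[(1R)-1-[(tert-butyldimethylsilyl)oxy]-3-oxopropyl]-2,2-dimethyl-1,3-dioxolan-4-yl]-2-oxoethyl benzoate, via secondary ozonide 9 (not isolated)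
Conditions: O3, CH2Cl2, −78 °C; PPh3, −78 °C to rt; used without chromatography
Reagents that add atoms: ozone, [O-][O+]=O
Why: Ozonolysis of the terminal alkene with reductive work-up gives the C6 aldehyde; the benzoate ring, silyl ether and acetonide are inert to ozone at −78 °C, and the β-silyloxy aldehyde is made only one step before use.

Step 7
Reactants: 10 2-[(4S,5S)-5-[(1R)-1-[(tert-butyldimethylsilyl)oxy]-3-oxopropyl]-2,2-dimethyl-1,3-dioxolan-4-yl]-2-oxoethyl benzoate
Product: 11 [(1S,2S,3S,4R)-4-[(tert-butyldimethylsilyl)oxy]-1-hydroxy-2,3-(isopropylidenedioxy)-6-oxocyclohexyl]methyl benzoate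
Conditions: 2-(pentafluorophenyl)-6,7-dihydro-5H-pyrrolo[2,1-c][1,2,4]triazol-2-ium tetrafluoroborate (15 mol %), Et3N (15 mol %), CH2Cl2 (0.05 M), 23 °C
Reagents that add atoms: none
Why: Et3N frees the triazolylidene, which adds to the only aldehyde (C6); proton transfer gives the Breslow enaminol, an acyl-anion equivalent whose C6 attacks the C1 ketone, and proton shift with loss of the carbene releases α-ketol 11 and turns the catalyst over. The closest known reaction type is the carbene-catalysed intramolecular crossed aldehyde–ketone benzoin cyclisation, established for 1,6-keto-aldehydes and for highly oxygenated, carbohydrate-derived dicarbonyl substrates. The six-membered ring closes in a 6-exo-trig mode, C6 attacking the exocyclic C1=O. The new C1 stereocentre is set by C2: the trans-dioxolane forces O2 and O3 equatorial in a chair transition state, which places the forming C1–C6 bond anti to the C2–O bond (a Felkin–Anh arrangement) and gives the C7H2OBz group the equatorial site beside C2–H and the carbonyl oxygen the axial site, so the hydroxyl forms axial and cis to O2 (1S). The same isomer carries its larger C1 substituent equatorial, so reversibility of the benzoin step should reinforce the kinetic preference. Chemoselectivity rests on the substrate: only one aldehyde can form an acyl anion, and the ketone is activated by α-oxygens on both sides. The weakly basic, substoichiometric conditions are needed so that enolisation of the β-silyloxy aldehyde (E1cB loss of silanolate or five-membered aldol closure from C5) and epimerisation or ring opening at C2 do not compete. The C4 silyloxy group is a spectator, axial in this chair for the major epimer and equatorial for the minor one, and is removed in step 8.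

Step 8
Reactants: 11 [(1S,2S,3S,4R)-4-[(tert-butyldimethylsilyl)oxy]-1-hydroxy-2,3-(isopropylidenedioxy)-6-oxocyclohexyl]methyl benzoate
Product: 12 [(1S,2S,3R)-1-hydroxy-2,3-(isopropylidenedioxy)-6-oxocyclohex-4-en-1-yl]methyl benzoate
Conditions: 1,8-diazabicyclo[5.4.0]undec-7-ene (1.2 equiv), CH2Cl2, 0 °C to rt
Reagents that add atoms: none
Why: E1cB elimination: the ketone can enolise only toward C5 because C1 is quaternary, and the axial C4 silyloxy group of the major epimer is aligned with the enolate π-system, so loss of silanolate gives the C4=C5 enone and removes the C4 stereocentre.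

Step 9
Reactants: 12 [(1S,2S,3R)-1-hydroxy-2,3-(isopropylidenedioxy)-6-oxocyclohex-4-en-1-yl]methyl benzoate
Product: 13 [(1S,2S,3R)-3-hydroxy-1,2-(isopropylidenedioxy)-6-oxocyclohex-4-en-1-yl]methyl benzoate
Conditions: p-toluenesulfonic acid monohydrate (TsOH·H2O, 5 mol %), acetone, rt
Reagents that add atoms: none
Why: Acid-catalysed acetal migration under thermodynamic control: ionisation of the strained trans-fused dioxolane at O3 leaves an oxocarbenium ion on O2 that is trapped by the cis C1 hydroxyl, giving the less strained cis-fused 1,2-acetonide and freeing only the C3 hydroxyl.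

Step 10
Reactants: 13 [(1S,2S,3R)-3-hydroxy-1,2-(isopropylidenedioxy)-6-oxocyclohex-4-en-1-yl]methyl benzoate
Product: 14 [(1S,2S,3R)-3-(benzoyloxy)-1,2-(isopropylidenedioxy)-6-oxocyclohex-4-en-1-yl]methyl benzoate
Conditions: PhCOCl (1.3 equiv), pyridine, 4-(dimethylamino)pyridine (5 mol %), CH2Cl2, 0 °C
Reagents that add atoms: benzoyl chloride, O=C(Cl)c1ccccc1
Why: Standard acylation with an acyl chloride under nucleophilic catalysis; the allylic C3 hydroxyl is the only free hydroxyl, so the benzoate can go nowhere else.

Step 11
Reactants: 14 [(1S,2S,3R)-3-(benzoyloxy)-1,2-(isopropylidenedioxy)-6-oxocyclohex-4-en-1-yl]methyl benzoate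
Product: 15 zeylenone, [(1S,2S,3R)-3-(benzoyloxy)-1,2-dihydroxy-6-oxocyclohex-4-en-1-yl]methyl benzoate
Conditions: CF3CO2H/H2O (9:1), CH2Cl2, 0 °C to rt
Reagents that add atoms: none
Why: Aqueous acid hydrolysis of the isopropylidene acetal; benzoates are stable to these conditions, and the low temperature should suppress acid-promoted benzoyl migration from O3 to O2.

Step 12
Reactants: 15 zeylenone, [(1S,2S,3R)-3-(benzoyloxy)-1,2-dihydroxy-6-oxocyclohex-4-en-1-yl]methyl benzoate
Product: 16 2-O-acetylzeylenone, [(1S,2S,3R)-2-acetoxy-3-(benzoyloxy)-1-hydroxy-6-oxocyclohex-4-en-1-yl]methyl benzoate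
Conditions: Ac2O, pyridine, 0 °C to rt
Reagents that add atoms: acetic anhydride, CC(=O)OC(C)=O
Why: Acetylation discriminates the secondary C2 hydroxyl from the tertiary C1 hydroxyl, which does not acylate under pyridine/Ac2O without forcing; acetylation should outrun base-promoted benzoyl migration.

## Compound list

1 | dimethyl (4S,5S)-2,2-dimethyl-1,3-dioxolane-4,5-dicarboxylate (dimethyl 2,3-O-isopropylidene-D-tartrate) | COC(=O)[C@H]1OC(C)(C)O[C@@H]1C(=O)OC | starting material
2 | methyl (4S,5S)-5-formyl-2,2-dimethyl-1,3-dioxolane-4-carboxylate | O=C[C@H]1OC(C)(C)O[C@@H]1C(=O)OC | intermediate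
3 | allyl bromide (3-bromoprop-1-ene) | C=CCBr | starting material
4 | methyl (4S,5R)-5-[(1R)-1-hydroxybut-3-en-1-yl]-2,2-dimethyl-1,3-dioxolane-4-carboxylate (O4 anti to O3) | C=CC[C@@H](O)[C@H]1OC(C)(C)O[C@@H]1C(=O)OC | intermediate
5 | methyl (4S,5S)-5-[(1R)-1-[(tert-butyldimethylsilyl)oxy]but-3-en-1-yl]-2,2-dimethyl-1,3-dioxolane-4-carboxylate | C=CC[C@@H](O[Si](C)(C)C(C)(C)C)[C@H]1OC(C)(C)O[C@@H]1C(=O)OC | intermediate
6 | chloroiodomethane | ClCI | starting material
7 | 2-chloro-1-[(4S,5S)-5-[(1R)-1-[(tert-butyldimethylsilyl)oxy]but-3-en-1-yl]-2,2-dimethyl-1,3-dioxolan-4-yl]ethan-1-one | C=CC[C@@H](O[Si](C)(C)C(C)(C)C)[C@H]1OC(C)(C)O[C@@H]1C(=O)CCl | intermediate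
8 | 2-[(4S,5S)-5-[(1R)-1-[(tert-butyldimethylsilyl)oxy]but-3-en-1-yl]-2,2-dimethyl-1,3-dioxolan-4-yl]-2-oxoethyl benzoate | C=CC[C@@H](O[Si](C)(C)C(C)(C)C)[C@H]1OC(C)(C)O[C@@H]1C(=O)COC(=O)c1ccccc1 | intermediate
9 | secondary ozonide of 8: the 3-substituted 1,2,4-trioxolane formed from the terminal alkene, either configuration at the trioxolane carbon, other centres as in 8 | O1OC(C[C@@H](O[Si](C)(C)C(C)(C)C)[C@H]2OC(C)(C)O[C@@H]2C(=O)COC(=O)c2ccccc2)OC1 | intermediate
10 | 2-[(4S,5S)-5-[(1R)-1-[(tert-butyldimethylsilyl)oxy]-3-oxopropyl]-2,2-dimethyl-1,3-dioxolan-4-yl]-2-oxoethyl benzoate (keto-aldehyde; C6 aldehyde, C1 ketone) | O=CC[C@@H](O[Si](C)(C)C(C)(C)C)[C@H]1OC(C)(C)O[C@@H]1C(=O)COC(=O)c1ccccc1 | intermediate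
11 | [(1S,2S,3S,4R)-4-[(tert-butyldimethylsilyl)oxy]-1-hydroxy-2,3-(isopropylidenedioxy)-6-oxocyclohexyl]methyl benzoate (1-OH cis to O2, O2 trans to O3, O4 cis to O3) | O=C1C[C@@H](O[Si](C)(C)C(C)(C)C)[C@H]2OC(C)(C)O[C@@H]2[C@@]1(O)COC(=O)c1ccccc1 | intermediate
12 | [(1S,2S,3R)-1-hydroxy-2,3-(isopropylidenedioxy)-6-oxocyclohex-4-en-1-yl]methyl benzoate | O=C1C=C[C@H]2OC(C)(C)O[C@@H]2[C@@]1(O)COC(=O)c1ccccc1 | intermediate
13 | [(1S,2S,3R)-3-hydroxy-1,2-(isopropylidenedioxy)-6-oxocyclohex-4-en-1-yl]methyl benzoate | O=C1C=C[C@@H](O)[C@@H]2OC(C)(C)O[C@]12COC(=O)c1ccccc1 | intermediate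
14 | [(1S,2S,3R)-3-(benzoyloxy)-1,2-(isopropylidenedioxy)-6-oxocyclohex-4-en-1-yl]methyl benzoate | O=C1C=C[C@@H](OC(=O)c3ccccc3)[C@@H]2OC(C)(C)O[C@]12COC(=O)c1ccccc1 | intermediate
15 | zeylenone, [(1S,2S,3R)-3-(benzoyloxy)-1,2-dihydroxy-6-oxocyclohex-4-en-1-yl]methyl benzoate | O[C@H]1[C@H](OC(=O)c2ccccc2)C=CC(=O)[C@]1(O)COC(=O)c1ccccc1 | intermediate
16 | 2-O-acetylzeylenone, [(1S,5R,6S)-6-acetoxy-5-(benzoyloxy)-1-hydroxy-2-oxocyclohex-3-en-1-yl]methyl benzoate | CC(=O)O[C@H]1[C@H](OC(=O)c2ccccc2)C=CC(=O)[C@]1(O)COC(=O)c1ccccc1 | target

## Step count and least certain steps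

Total: 12 steps. Longest linear sequence: 12 steps (1 to 16); the route is fully linear.

**Step 7 (key step).**
- Most likely failure: base-triggered enolisation of the β-silyloxy aldehyde. Loss of silanolate would give an enal that diverts the carbene, and aldol closure from C5 onto the ketone would give a five-membered ring.
- Second concern: insufficient discrimination between the two ketone faces, which would give the C1 epimer.
- Fallback, setting out from 8 and returning at 11, without carbene or base:
  - Takai–Lombardo methylenation of the C1 ketone (Zn, CH2Br2, TiCl4, THF/CH2Cl2) would give the exocyclic-methylene diene F1.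
  - Ring-closing metathesis with the second-generation Grubbs catalyst (CH2Cl2, 40 °C) would close the C1=C6 cyclohexene F2.
  - Dihydroxylation (OsO4 cat., N-methylmorpholine N-oxide, acetone/H2O) would give the cis-1,6-diol F3. The reagent is expected to add anti to the axial C4 silyloxy group, on the face of O2.
  - Oxidation of the secondary C6 hydroxyl (SO3·pyridine, Me2SO, Et3N) returns to 11.

**Step 1.**
- Most likely failure: over-reduction and statistical mixtures, because both esters are equally reactive, together with hydration or epimerisation of the aldehyde during isolation.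
- Fallback, setting out from 1 and returning at 2:
  - Mono-saponification (KOH, 1 equiv, MeOH) gives the half-acid F4.
  - Chemoselective reduction of the acid (BH3·SMe2, THF) gives the hydroxy ester F5.
  - Swern oxidation returns to 2.

**Step 4.**
- Most likely failure: a second addition of the carbenoid to the ketone on warming (chlorohydrin or epoxide formation), or deprotonation at C2 by excess organolithium.
- Fallback, setting out from 5 and returning at 8, bypassing 7:
  - Saponification (LiOH, THF/H2O) gives the carboxylic acid F6.
  - Activation with isobutyl chloroformate and N-methylmorpholine gives the mixed carbonic anhydride F7, which acylates diazomethane to the diazoketone F8.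
  - O–H insertion into benzoic acid catalysed by Rh2(OAc)4 gives 8 directly.

**Step 8.**
- Most likely failure: sluggish loss of the silyloxy group, particularly from the minor equatorial C4 epimer. Prolonged exposure to base would allow benzoyl migration or α-ketol rearrangement.
- Fallback, setting out from 11 and returning at 12:
  - Desilylation (HF·pyridine, THF) gives the C4 alcohol F9.
  - Mesylation of the secondary hydroxyl (MeSO2Cl, Et3N, CH2Cl2, 0 °C) gives the C4 mesylate F10, which eliminates in the same flask to 12.

**Step 9.**
- Most likely failure: an incomplete shift that stops at an equilibrium mixture of the two acetonides, or partial hydrolysis by adventitious water.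
- Fallback, setting out from 12 and returning at 15; it abandons the acetonide relay and relies on steric differentiation:
  - Full hydrolysis (CF3CO2H/H2O) gives the 1,2,3-triol F11.
  - One equivalent of PhCOCl in pyridine/CH2Cl2 at −40 °C should acylate the less hindered allylic C3 hydroxyl in preference to the C2 hydroxyl, which is flanked by the quaternary C1, and so give 15.

## Further compounds

F1 | step 7 | 2-[(4R,5S)-5-[(1R)-1-[(tert-butyldimethylsilyl)oxy]but-3-en-1-yl]-2,2-dimethyl-1,3-dioxolan-4-yl]prop-2-en-1-yl benzoate | C=CC[C@@H](O[Si](C)(C)C(C)(C)C)[C@H]1OC(C)(C)O[C@@H]1C(=C)COC(=O)c1ccccc1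
F2 | step 7 | 1-(benzoyloxymethyl)-4-[(tert-butyldimethylsilyl)oxy]-2,3-(isopropylidenedioxy)cyclohex-1(6)-ene, target numbering, O2 trans to O3, O4 cis to O3, centres as in 8 | C1(COC(=O)c3ccccc3)=CC[C@@H](O[Si](C)(C)C(C)(C)C)[C@H]2OC(C)(C)O[C@@H]21
F3 | step 7 | 1-(benzoyloxymethyl)-4-[(tert-butyldimethylsilyl)oxy]-2,3-(isopropylidenedioxy)cyclohexane-1,6-diol, target numbering, 1-OH and 6-OH cis to each other and to O2 | O[C@@H]1C[C@@H](O[Si](C)(C)C(C)(C)C)[C@H]2OC(C)(C)O[C@@H]2[C@@]1(O)COC(=O)c1ccccc1
F4 | step 1 | (4S,5S)-5-(methoxycarbonyl)-2,2-dimethyl-1,3-dioxolane-4-carboxylic acid | OC(=O)[C@H]1OC(C)(C)O[C@@H]1C(=O)OC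
F5 | step 1 | methyl (4S,5R)-5-(hydroxymethyl)-2,2-dimethyl-1,3-dioxolane-4-carboxylate | OC[C@H]1OC(C)(C)O[C@@H]1C(=O)OC
F6 | step 4 | (4S,5S)-5-[(1R)-1-[(tert-butyldimethylsilyl)oxy]but-3-en-1-yl]-2,2-dimethyl-1,3-dioxolane-4-carboxylic acid | C=CC[C@@H](O[Si](C)(C)C(C)(C)C)[C@H]1OC(C)(C)O[C@@H]1C(=O)O
F7 | step 4 | mixed anhydride of F6 with isobutyl hydrogen carbonate | C=CC[C@@H](O[Si](C)(C)C(C)(C)C)[C@H]1OC(C)(C)O[C@@H]1C(=O)OC(=O)OCC(C)C
F8 | step 4 | 2-diazo-1-[(4S,5S)-5-[(1R)-1-[(tert-butyldimethylsilyl)oxy]but-3-en-1-yl]-2,2-dimethyl-1,3-dioxolan-4-yl]ethan-1-one | C=CC[C@@H](O[Si](C)(C)C(C)(C)C)[C@H]1OC(C)(C)O[C@@H]1C(=O)C=[N+]=[N-]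
F9 | step 8 | [(1S,2S,3R,4R)-1,4-dihydroxy-2,3-(isopropylidenedioxy)-6-oxocyclohexyl]methyl benzoate, target numbering | O=C1C[C@@H](O)[C@H]2OC(C)(C)O[C@@H]2[C@@]1(O)COC(=O)c1ccccc1
F10 | step 8 | C4 methanesulfonate of F9 | O=C1C[C@@H](OS(C)(=O)=O)[C@H]2OC(C)(C)O[C@@H]2[C@@]1(O)COC(=O)c1ccccc1
F11 | step 9 | [(1S,2S,3R)-1,2,3-trihydroxy-6-oxocyclohex-4-en-1-yl]methyl benzoate, target numbering | O=C1C=C[C@@H](O)[C@H](O)[C@@]1(O)COC(=O)c1ccccc1
A1 | alternative 1 | 1-O-triethylsilyl-2-O-acetylzeylenone | CC(=O)O[C@H]1[C@H](OC(=O)c2ccccc2)C=CC(=O)[C@]1(O[Si](CC)(CC)CC)COC(=O)c1ccccc1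
A2 | alternative 1 | 1,3-dioxoisoindolin-2-yl 3-acetoxy-2-(benzoyloxy)-4-[(benzoyloxy)methyl]-5-oxo-4-[(triethylsilyl)oxy]hept-6-ynoate, chain C3 and C4 configured as C2 and C1 of the target, chain C2 either epimer | CC(=O)O[C@@H](C(OC(=O)c1ccccc1)C(=O)ON1C(=O)c2ccccc2C1=O)[C@@](O[Si](CC)(CC)CC)(COC(=O)c1ccccc1)C(=O)C#C
A3 | alternative 2 | furfuryl benzoate | O=C(OCc1ccco1)c1ccccc1
A4 | alternative 2 | 2-bromoacrolein | C=C(Br)C=O
A5 | alternative 2 | 1-(benzoyloxymethyl)-2-endo-bromo-7-oxabicyclo[2.2.1]hept-5-ene-2-exo-carbaldehyde | O=C[C@]1(Br)C[C@H]2C=C[C@]1(COC(=O)c1ccccc1)O2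
A6 | alternative 3 | 1-(benzoyloxymethyl)cyclohexa-2,5-dien-1-ol | OC1(COC(=O)c2ccccc2)C=CCC=C1
A7 | alternative 3 | syn-2,3-epoxy-1-(benzoyloxymethyl)cyclohex-5-en-1-ol, oxirane cis to the hydroxyl | O[C@]1(COC(=O)c2ccccc2)C=CC[C@@H]2O[C@H]12
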